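**Plan**

Retrosynthesis: the three silyl ethers come off first. The C8'–C7' bond is then cut (lactone enolate plus benzylic bromide), the C7–OH bond is exchanged for a C7–C8' bond to give an endo-aryl cyclopropane fused to the butyrolactone, and that cyclopropane is cut at C8'–C8 and C8'–C7 to a (Z)-cinnamyl diazoacetate. Both aryl halves go back to vanillin.
What makes the key step possible: the benzylic carbinol carbon C7 and the lactone α-carbon C8' (beside the C9' carbonyl) are both bonded to C8, the β-carbon of the butyrolactone ring. A C7–C8' bond would therefore close a cyclopropane C7–C8–C8' with an aryl donor on C7 and a carbonyl acceptor on C8', and the target is its hydration product.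
Forward: one intramolecular carbene addition builds the lactone ring and the three-membered ring at once (C8–C8' and C7–C8' bonds). Water then breaks the C7–C8' bond again, the second aromatic unit is attached to C8' by enolate alkylation, and fluoride frees the three hydroxyl groups.
Stereochemistry: the chiral rhodium catalyst fixes C8 in the carbene addition, and the Z alkene geometry, carried over as an endo aryl group, fixes the relative configuration of the future C7. Backside attack of water inverts that carbon to 7S (an E alkene would end as the 7-epimer), and the C8 substituent sends the benzyl bromide to the opposite enolate face to set C8'.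

Key step: step 7

Remark on numbering: lignan numbering is used (C7 carbinol carbon, C8 lactone β-carbon, C9 lactone OCH2, C8' lactone α-carbon, C9' lactone carbonyl, C7' benzylic CH2 of the second aryl unit); in the bicyclic lactone, C1, C5 and C6 are the later C8', C8 and C7.

Assumption: Rh2(5R-MEPY)4, dirhodium tetrakis[methyl (5R)-2-oxopyrrolidine-5-carboxylate], a divalent rhodium carboxamidate dimer, is taken to select the alkene face that leads to the (1S,5R,6S) lactone, as is usual for this catalyst family with allyl diazoacetates. If the antipode were to form, Rh2(5S-MEPY)4 would be used with no other change.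

**Route**

Step 1
Reactants: 1 vanillin
Product: 2 3-methoxy-4-(triisopropylsilyloxy)benzaldehyde (O-TIPS vanillin)
Conditions: TIPSCl, imidazole, DMF, rt
Reagents that add atoms: triisopropylsilyl chloride (TIPSCl), CC(C)[Si](Cl)(C(C)C)C(C)C
Why: imidazole-promoted O-silylation of a phenol with TIPSCl is routine, the aldehyde is not affected, and the bulky aryl silyl ether should survive the amide bases, hydride reagents and Lewis acid used later while keeping the ring electron-rich for step 7.

Step 2
Reactants: 2 O-TIPS vanillin; 3 methyl bis(2,2,2-trifluoroethyl)phosphonoacetate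
Product: 4 methyl (Z)-3-[3-methoxy-4-(triisopropylsilyloxy)phenyl]prop-2-enoate
Conditions: KN(SiMe3)2, 18-crown-6, THF, −78 °C
Reagents that add atoms: none
Why: in the Still–Gennari variant of the Horner–Wadsworth–Emmons olefination the electron-poor bis(trifluoroethyl) phosphonate and a crown-ether-separated potassium counter-ion make elimination from the first-formed adduct faster than its equilibration, which with aromatic aldehydes should give the Z enoate needed for an endo aryl group later.

Step 3
Reactants: 4 (Z)-cinnamate ester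
Product: 5 (Z)-3-[3-methoxy-4-(triisopropylsilyloxy)phenyl]prop-2-en-1-ol
Conditions: i-Bu2AlH, CH2Cl2, −78 °C; aq. potassium sodium tartrate
Reagents that add atoms: none
Why: i-Bu2AlH reduces an α,β-unsaturated ester by 1,2-addition to the allylic alcohol at −78 °C and touches neither the Z double bond nor the aryl silyl ether.

Step 4
Reactants: 5 (Z)-allylic alcohol; 6 bromoacetyl bromide
Product: 7 (Z)-3-[3-methoxy-4-(triisopropylsilyloxy)phenyl]prop-2-en-1-yl bromoacetate
Conditions: NaHCO3, MeCN, 0 °C
Reagents that add atoms: none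
Why: acylation of a primary alcohol by an acid bromide under bicarbonate buffering is fast at 0 °C and is the usual first stage of the ditosylhydrazine route to diazoacetates, the weak base keeping the acid-sensitive Z-cinnamyl system from isomerising or ionising.

Step 5
Reactants: 7 (Z)-allyl bromoacetate
Product: 9 (Z)-3-[3-methoxy-4-(triisopropylsilyloxy)phenyl]prop-2-en-1-yl diazoacetate, via N-alkyl-N,N'-ditosylhydrazide 8 (not isolated)
Conditions: TsNHNHTs, DBU, THF, 0 °C
Reagents that add atoms: N,N'-ditosylhydrazine (TsNHNHTs), Cc1ccc(cc1)S(=O)(=O)NNS(=O)(=O)c1ccc(C)cc1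
Why: N,N'-ditosylhydrazine is alkylated by the bromoacetate and DBU then expels two p-toluenesulfinate ions from the N-alkyl hydrazide (sulfinate eliminations of the Bamford–Stevens kind), a standard and mild diazoacetate synthesis that leaves the Z alkene and the ester alone.

Step 6
Reactants: 9 (Z)-allyl diazoacetate
Product: 10 (1S,5R,6S)-6-[3-methoxy-4-(triisopropylsilyloxy)phenyl]-3-oxabicyclo[3.1.0]hexan-2-one (aryl endo)
Conditions: Rh2(5R-MEPY)4 (1 mol %), CH2Cl2, reflux, slow addition of 9
Reagents that add atoms: none
Why: the intramolecular cyclopropanation of allyl diazoacetates by chiral divalent rhodium carboxamidates is a concerted carbene addition that closes the five-membered lactone and the cyclopropane together, carries the Z geometry stereospecifically into an endo aryl group at C6, and lets the ligand pocket choose the alkene face so that C5 (later C8) is set by the catalyst and C6 (latent C7) relative to it, Z-disubstituted allyl esters being the substrates on which these catalysts are most selective.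

Step 7
Reactants: 10 endo-aryl cyclopropane lactone
Product: 11 (4R)-4-[(S)-hydroxy[3-methoxy-4-(triisopropylsilyloxy)phenyl]methyl]oxolan-2-one
Conditions: Sc(OTf)3 (10 mol %), H2O (10 equiv), THF, 0 °C
Reagents that add atoms: water, O
Why: Coordination of Sc(OTf)3 to the lactone carbonyl weakens the C1–C6 bond of the cyclopropane, which, unlike the ring-fusion bond C1–C5, lies out of the lactone plane and can overlap with the carbonyl π* orbital, and whose far end (C6) carries the electron-rich aryl donor; water then attacks C6 from the side opposite C1, the scandium enolate leaves and is protonated to the C8' methylene. The closest known reaction type is the Lewis-acid-promoted SN2-like ring opening (oxy-homo-Michael addition) of aryl donor–acceptor cyclopropanes, cyclopropane-fused lactones among them, by alcohols or water with inversion at the benzylic carbon; most of those substrates carry two acceptors, so the single lactone carbonyl is the point at which this substrate stretches that chemistry. No ring is closed: the three-membered ring opens and the butyrolactone closed in step 6 is released unchanged. C7 becomes S through inversion at C6 of the endo-aryl bicycle (controlled by the backside trajectory, hence by the Z geometry fixed in steps 2 and 6), and C8, the former C5, is not involved. The step needs cleavage of C1–C6 only and no ionisation to a free benzylic cation; the aryl group on C6 and the carbonyl on C1 secure the regiochemistry, and because an enolate stabilised by one carbonyl is a reluctant leaving group the bond should not break before the nucleophile arrives, which excess water, a mild water-tolerant triflate and 0 °C are chosen to support.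

Step 8
Reactants: 11 hydroxy lactone
Product: 12 (4R)-4-[(S)-(tert-butyldimethylsilyloxy)[3-methoxy-4-(triisopropylsilyloxy)phenyl]methyl]oxolan-2-one (7-O-TBS lactone)
Conditions: TBSOTf, 2,6-lutidine, CH2Cl2, −78 °C
Reagents that add atoms: tert-butyldimethylsilyl triflate (TBSOTf), CC(C)(C)[Si](C)(C)OS(=O)(=O)C(F)(F)F
Why: silylation of a secondary alcohol with TBSOTf and 2,6-lutidine at −78 °C is fast and non-acidic, so the benzylic hydroxyl is masked for the enolate chemistry before it can ionise or attack the lactone, and no stereocenter is involved.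

Step 9
Reactants: 2 O-TIPS vanillin
Product: 13 [3-methoxy-4-(triisopropylsilyloxy)phenyl]methanol (O-TIPS vanillyl alcohol)
Conditions: NaBH4, MeOH, 0 °C
Reagents that add atoms: none
Why: NaBH4 reduces the aromatic aldehyde to the benzylic alcohol chemoselectively and the aryl TIPS ether is stable to cold methanolic borohydride.

Step 10
Reactants: 13 O-TIPS vanillyl alcohol
Product: 14 4-(bromomethyl)-2-methoxy-1-(triisopropylsilyloxy)benzene (O-TIPS vanillyl bromide)
Conditions: PBr3, Et2O, 0 °C
Reagents that add atoms: phosphorus tribromide (PBr3), BrP(Br)Br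
Why: PBr3 turns a primary benzylic alcohol into the bromide through a phosphite ester and SN2 displacement by bromide at 0 °C, which is the customary route to electron-rich benzylic bromides that are used at once.

Step 11
Reactants: 12 7-O-TBS lactone; 14 O-TIPS vanillyl bromide
Product: 15 (3R,4R)-4-[(S)-(tert-butyldimethylsilyloxy)[3-methoxy-4-(triisopropylsilyloxy)phenyl]methyl]-3-[3-methoxy-4-(triisopropylsilyloxy)benzyl]oxolan-2-one (tris-silyl ether of the target)
Conditions: LiN(SiMe3)2, THF, −78 °C; then 14, DMPU, −78 to −40 °C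
Reagents that add atoms: none
Why: alkylation of the lithium enolate of a β-substituted γ-butyrolactone with a benzylic bromide is the classical way to dibenzylbutyrolactone lignans, and the bulky silyloxy(aryl)methyl group on C8 should shield one face of the planar enolate so that the benzyl group enters anti and C8' is formed as R (trans lactone), while C7 and C8 are not enolisable and stay as they are.

Step 12
Reactants: 15 tris-silyl ether of the target
Product: 16 (7S,8R,8'R)-7-hydroxymatairesinol
Conditions: Bu4NF, AcOH (1:1), THF, 0 °C to rt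
Reagents that add atoms: none
Why: fluoride cleaves the two aryl TIPS ethers and the benzylic TBS ether through pentacoordinate silicates, and the acetic acid buffer keeps the freed phenols protonated so that neither a p-quinone methide at C7 nor enolisation at C8' can erode the stereocenters.

**Compound list**

1 | vanillin (4-hydroxy-3-methoxybenzaldehyde) | COc1cc(C=O)ccc1O | starting material
2 | O-TIPS vanillin: 3-methoxy-4-(triisopropylsilyloxy)benzaldehyde | COc1cc(C=O)ccc1O[Si](C(C)C)(C(C)C)C(C)C | intermediate
3 | methyl bis(2,2,2-trifluoroethyl)phosphonoacetate | COC(=O)CP(=O)(OCC(F)(F)F)OCC(F)(F)F | starting material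
4 | (Z)-cinnamate ester: methyl (Z)-3-[3-methoxy-4-(triisopropylsilyloxy)phenyl]prop-2-enoate | COC(=O)/C=C\c1ccc(O[Si](C(C)C)(C(C)C)C(C)C)c(OC)c1 | intermediate
5 | (Z)-allylic alcohol: (Z)-3-[3-methoxy-4-(triisopropylsilyloxy)phenyl]prop-2-en-1-ol | OC/C=C\c1ccc(O[Si](C(C)C)(C(C)C)C(C)C)c(OC)c1 | intermediate
6 | bromoacetyl bromide | BrCC(Br)=O | starting material
7 | (Z)-allyl bromoacetate: (Z)-3-[3-methoxy-4-(triisopropylsilyloxy)phenyl]prop-2-en-1-yl bromoacetate | BrCC(=O)OC/C=C\c1ccc(O[Si](C(C)C)(C(C)C)C(C)C)c(OC)c1 | intermediate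
8 | N-alkyl-N,N'-ditosylhydrazide: (Z)-3-[3-methoxy-4-(triisopropylsilyloxy)phenyl]prop-2-en-1-yl 2-[1,2-bis(p-tolylsulfonyl)hydrazin-1-yl]acetate | Cc1ccc(cc1)S(=O)(=O)NN(CC(=O)OC/C=C\c1ccc(O[Si](C(C)C)(C(C)C)C(C)C)c(OC)c1)S(=O)(=O)c1ccc(C)cc1 | intermediate (not isolated)
9 | (Z)-allyl diazoacetate: (Z)-3-[3-methoxy-4-(triisopropylsilyloxy)phenyl]prop-2-en-1-yl diazoacetate | [N-]=[N+]=CC(=O)OC/C=C\c1ccc(O[Si](C(C)C)(C(C)C)C(C)C)c(OC)c1 | intermediate
10 | endo-aryl cyclopropane lactone: (1S,5R,6S)-6-[3-methoxy-4-(triisopropylsilyloxy)phenyl]-3-oxabicyclo[3.1.0]hexan-2-one, aryl cis to the lactone ring | O=C1OC[C@@H]2[C@H](c3ccc(O[Si](C(C)C)(C(C)C)C(C)C)c(OC)c3)[C@H]12 | intermediate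
11 | hydroxy lactone: (4R)-4-[(S)-hydroxy[3-methoxy-4-(triisopropylsilyloxy)phenyl]methyl]oxolan-2-one | C1C(=O)OC[C@@H]1[C@H](O)c2ccc(O[Si](C(C)C)(C(C)C)C(C)C)c(OC)c2 | intermediate
12 | 7-O-TBS lactone: (4R)-4-[(S)-(tert-butyldimethylsilyloxy)[3-methoxy-4-(triisopropylsilyloxy)phenyl]methyl]oxolan-2-one | C1C(=O)OC[C@@H]1[C@H](O[Si](C)(C)C(C)(C)C)c2ccc(O[Si](C(C)C)(C(C)C)C(C)C)c(OC)c2 | intermediate
13 | O-TIPS vanillyl alcohol: [3-methoxy-4-(triisopropylsilyloxy)phenyl]methanol | COc1cc(CO)ccc1O[Si](C(C)C)(C(C)C)C(C)C | intermediate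
14 | O-TIPS vanillyl bromide: 4-(bromomethyl)-2-methoxy-1-(triisopropylsilyloxy)benzene | COc1cc(CBr)ccc1O[Si](C(C)C)(C(C)C)C(C)C | intermediate
15 | tris-silyl ether of the target: (3R,4R)-4-[(S)-(tert-butyldimethylsilyloxy)[3-methoxy-4-(triisopropylsilyloxy)phenyl]methyl]-3-[3-methoxy-4-(triisopropylsilyloxy)benzyl]oxolan-2-one | COc1cc(C[C@H]2C(=O)OC[C@@H]2[C@H](O[Si](C)(C)C(C)(C)C)c3ccc(O[Si](C(C)C)(C(C)C)C(C)C)c(OC)c3)ccc1O[Si](C(C)C)(C(C)C)C(C)C | intermediate
16 | (7S,8R,8'R)-7-hydroxymatairesinol: (3R,4R)-4-[(S)-hydroxy(4-hydroxy-3-methoxyphenyl)methyl]-3-(4-hydroxy-3-methoxybenzyl)oxolan-2-one | COc1cc(C[C@H]2C(=O)OC[C@@H]2[C@H](O)c2ccc(O)c(OC)c2)ccc1O | target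

**Count and risks**

Total step count: 12 steps (one in-flask intermediate, 8).
Longest linear sequence: 10 steps from vanillin (steps 1 to 8, then 11 and 12); steps 9 and 10 are a two-step branch from 2.

Steps most likely to fail:

Step 7. What may go wrong: too little activation by a single carbonyl, so that the ring does not open; ionisation at the benzylic carbon before water arrives, with loss of the C7 configuration; or Lewis-acid-promoted translactonisation of the product onto the new hydroxyl. The fallback gives up the cyclopropane and sets C7 and C8 by an Evans syn-aldol reaction; it sets out from 2 and comes back to the route at 12. (S)-4-Benzyl-2-oxazolidinone would be acylated with pent-4-enoyl chloride (n-BuLi, THF, −78 °C) to (S)-4-benzyl-3-(pent-4-enoyl)oxazolidin-2-one F1. Its Z boron enolate (Bu2BOTf, i-Pr2NEt, CH2Cl2, −78 to 0 °C) should add to 2 to give the syn aldol adduct F2, in which the α-carbon is the future C8 and the carbinol carbon is C7, both in the required sense for the (S)-auxiliary. TBSOTf and 2,6-lutidine would give the silyl ether F3, and LiBH4 (THF, MeOH, 0 °C) would remove the auxiliary reductively to the primary alcohol F4, whose CH2OH is the future C9. Lemieux–Johnson cleavage of the terminal alkene (OsO4 cat., NaIO4, 2,6-lutidine, dioxane–water) would give an aldehyde that closes to the lactol F5, and oxidation of the lactol (PhI(OAc)2, TEMPO cat., CH2Cl2) would give 12.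

Step 11. What may go wrong: self-condensation or solvolysis of the electron-rich benzylic bromide, double alkylation, or insufficient anti selectivity at C8'. The fallback introduces the benzyl group by aldol condensation and conjugate reduction; it sets out from 12 (with aldehyde 2 as the partner) and comes back at 15. The lithium enolate of 12 (LiN(SiMe3)2, THF, −78 °C) would add to 2 to give the β-hydroxy lactone F6 as a mixture of diastereomers. Mesylation (MsCl, Et3N, CH2Cl2, 0 °C) to the mesylate F7, which is not isolated, and elimination with DBU should give the (E)-α-arylidene lactone F8. Conjugate reduction (NaBH4, NiCl2·6H2O, MeOH–THF, 0 °C) would give 15 together with its C8' epimer F9, and DBU in toluene should equilibrate the only enolisable stereocenter toward the more stable trans lactone 15.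

Step 12. What may go wrong: epimerisation at C7 through a p-quinone methide, because the hindered benzylic silyl ether is cleaved only after the phenols are free, or incomplete desilylation. The fallback carries the C7 hydroxyl as a triethylsilyl ether and unmasks it before the phenols; it sets out from 11 and comes back at 16. TESOTf and 2,6-lutidine (CH2Cl2, −78 °C) would give the 7-O-TES lactone F10, and alkylation with 14 under the conditions of step 11 would give the tris-silyl ether F11. HF·pyridine buffered with pyridine (THF, 0 °C) should remove only the TES group while both phenols are still silylated, so that no quinone methide can form, and give the bis-TIPS ether F12. The two aryl TIPS ethers would then be cleaved quickly with Bu4NF and AcOH (THF, 0 °C) to give 16.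

**Further compounds**

F1 | step 7 | (S)-4-benzyl-3-(pent-4-enoyl)oxazolidin-2-one | C=CCCC(=O)N1C(=O)OC[C@@H]1Cc1ccccc1
F2 | step 7 | syn aldol adduct: (S)-4-benzyl-3-{(2S)-2-[(S)-hydroxy[3-methoxy-4-(triisopropylsilyloxy)phenyl]methyl]pent-4-enoyl}oxazolidin-2-one | C=CC[C@H](C(=O)N1C(=O)OC[C@@H]1Cc1ccccc1)[C@H](O)c1ccc(O[Si](C(C)C)(C(C)C)C(C)C)c(OC)c1
F3 | step 7 | silyl ether: (S)-4-benzyl-3-{(2S)-2-[(S)-(tert-butyldimethylsilyloxy)[3-methoxy-4-(triisopropylsilyloxy)phenyl]methyl]pent-4-enoyl}oxazolidin-2-one | C=CC[C@H](C(=O)N1C(=O)OC[C@@H]1Cc1ccccc1)[C@H](O[Si](C)(C)C(C)(C)C)c1ccc(O[Si](C(C)C)(C(C)C)C(C)C)c(OC)c1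
F4 | step 7 | primary alcohol: (2R)-2-[(S)-(tert-butyldimethylsilyloxy)[3-methoxy-4-(triisopropylsilyloxy)phenyl]methyl]pent-4-en-1-ol | C=CC[C@H](CO)[C@H](O[Si](C)(C)C(C)(C)C)c1ccc(O[Si](C(C)C)(C(C)C)C(C)C)c(OC)c1
F5 | step 7 | lactol: (4R)-4-[(S)-(tert-butyldimethylsilyloxy)[3-methoxy-4-(triisopropylsilyloxy)phenyl]methyl]oxolan-2-ol, mixture of anomers | C1C(O)OC[C@@H]1[C@H](O[Si](C)(C)C(C)(C)C)c2ccc(O[Si](C(C)C)(C(C)C)C(C)C)c(OC)c2
F6 | step 11 | β-hydroxy lactone: (4R)-4-[(S)-(tert-butyldimethylsilyloxy)(aryl)methyl]-3-[hydroxy(aryl)methyl]oxolan-2-one, aryl = 3-methoxy-4-(triisopropylsilyloxy)phenyl, mixture at C8' and C7' | COc1cc(C(O)C2C(=O)OC[C@@H]2[C@H](O[Si](C)(C)C(C)(C)C)c3ccc(O[Si](C(C)C)(C(C)C)C(C)C)c(OC)c3)ccc1O[Si](C(C)C)(C(C)C)C(C)C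
F7 | step 11 | mesylate of F6 | COc1cc(C(OS(C)(=O)=O)C2C(=O)OC[C@@H]2[C@H](O[Si](C)(C)C(C)(C)C)c3ccc(O[Si](C(C)C)(C(C)C)C(C)C)c(OC)c3)ccc1O[Si](C(C)C)(C(C)C)C(C)C
F8 | step 11 | (E)-α-arylidene lactone: (4R,E)-4-[(S)-(tert-butyldimethylsilyloxy)(aryl)methyl]-3-[3-methoxy-4-(triisopropylsilyloxy)benzylidene]oxolan-2-one | COc1cc(/C=C2/C(=O)OC[C@@H]2[C@H](O[Si](C)(C)C(C)(C)C)c3ccc(O[Si](C(C)C)(C(C)C)C(C)C)c(OC)c3)ccc1O[Si](C(C)C)(C(C)C)C(C)C
F9 | step 11 | C8' epimer of 15 (cis lactone, 3S,4R) | COc1cc(C[C@@H]2C(=O)OC[C@@H]2[C@H](O[Si](C)(C)C(C)(C)C)c3ccc(O[Si](C(C)C)(C(C)C)C(C)C)c(OC)c3)ccc1O[Si](C(C)C)(C(C)C)C(C)C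
F10 | step 12 | 7-O-TES lactone: (4R)-4-[(S)-(triethylsilyloxy)[3-methoxy-4-(triisopropylsilyloxy)phenyl]methyl]oxolan-2-one | C1C(=O)OC[C@@H]1[C@H](O[Si](CC)(CC)CC)c2ccc(O[Si](C(C)C)(C(C)C)C(C)C)c(OC)c2
F11 | step 12 | tris-silyl ether with TES at O7: (3R,4R)-4-[(S)-(triethylsilyloxy)(aryl)methyl]-3-[3-methoxy-4-(triisopropylsilyloxy)benzyl]oxolan-2-one | COc1cc(C[C@H]2C(=O)OC[C@@H]2[C@H](O[Si](CC)(CC)CC)c3ccc(O[Si](C(C)C)(C(C)C)C(C)C)c(OC)c3)ccc1O[Si](C(C)C)(C(C)C)C(C)C
F12 | step 12 | bis-TIPS ether of the target (free 7-OH) | COc1cc(C[C@H]2C(=O)OC[C@@H]2[C@H](O)c3ccc(O[Si](C(C)C)(C(C)C)C(C)C)c(OC)c3)ccc1O[Si](C(C)C)(C(C)C)C(C)C
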